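**Retrosynthetic overview**
1. Target 13 ⇐ one global reductive unmasking of 12 (three O-benzyl ethers and a trichloroethyl (TCE) sulfate ester).
2. C3–O–SO3 unit of 12 ⇐ C3–H of tri-O-benzylapigenin 6 plus an electrophilic O-sulfate donor 11 (new step: C3-zincation, then C–O bond formation at the peroxide oxygen).
3. Reagent 11 ⇐ TCE chlorosulfate 9 + H2O2; 9 ⇐ trichloroethanol + SO2Cl2.
4. Pyranone ring of 6 ⇐ oxidative cyclisation of 2'-hydroxychalcone 5 (O1–C2 bond); 5 ⇐ Claisen–Schmidt condensation of 3 + 4.
5. Ring order: A and B rings are purchased; the C ring is formed in step 3; the sulfate is installed last on the intact flavone.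

Assumption: the target is achiral (no stereocentres), so "single enantiomer" needs no stereocontrol. It is delivered as the free hydrogen sulfate as drawn, by cold H+ exchange of its ammonium salt.

**Route**

Step 1
Reactants: 1 2',4',6'-trihydroxyacetophenone; 2 benzyl bromide
Product: 3 1-[2,4-bis(benzyloxy)-6-hydroxyphenyl]ethan-1-one
Conditions: BnBr (2.1 equiv), K2CO3, DMF, rt
Reagents that add atoms: benzyl bromide, BrCc1ccccc1
Why: Williamson etherification; the two non-chelated phenols are alkylated while the OH hydrogen-bonded to the ketone stays free.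

Step 2
Reactants: 3; 4 4-(benzyloxy)benzaldehyde
Product: 5 (E)-1-[2,4-bis(benzyloxy)-6-hydroxyphenyl]-3-[4-(benzyloxy)phenyl]prop-2-en-1-one
Conditions: KOH (aq), EtOH–THF, rt, 24–48 h
Reagents that add atoms: 4-(benzyloxy)benzaldehyde, O=Cc1ccc(OCc2ccccc2)cc1
Why: Claisen–Schmidt aldol condensation of a methyl ketone with a non-enolisable aldehyde; dehydration gives the conjugated (E)-chalcone.

Step 3
Reactants: 5
Product: 6 5,7-bis(benzyloxy)-2-[4-(benzyloxy)phenyl]-4H-chromen-4-one (tri-O-benzylapigenin)
Conditions: I2 (10 mol %), DMSO, 130 °C, 1–2 h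
Reagents that add atoms: none
Why: I2/DMSO oxidative cyclisation of a 2'-hydroxychalcone (oxa-Michael closure then dehydrogenation, DMSO re-oxidising HI) forms the pyranone ring; catalytic iodine and short heating spare the benzyl ethers.

Step 4
Reactants: 7 2,2,2-trichloroethanol; 8 sulfuryl chloride
Product: 9 2,2,2-trichloroethyl chlorosulfate
Conditions: SO2Cl2 (1.0 equiv), pyridine, Et2O, −78 °C → rt
Reagents that add atoms: sulfuryl chloride, ClS(Cl)(=O)=O
Why: Mono-substitution of sulfuryl chloride by the alcohol at low temperature, the standard preparation of this known sulfating reagent.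

Step 5
Reactants: 9 (2 equiv); 10 hydrogen peroxide
Product: 11 bis(2,2,2-trichloroethoxysulfonyl) peroxide, Cl3CCH2O–SO2–O–O–SO2–OCH2CCl3
Conditions: 30% aq H2O2 (0.5 equiv), K2CO3, THF–H2O, −20 °C; extract into cold CH2Cl2; store and use as a titrated solution at ≤ −20 °C, never concentrated to dryness
Reagents that add atoms: hydrogen peroxide, OO
Why: Proposed new method: (new reagent, made by a known reaction class) HOO−, an α-effect nucleophile, displaces chloride at S(VI) to give TCE peroxymonosulfate, whose anion attacks a second chlorosulfate, while the β-CCl3 group blocks SN2 at carbon; the closest known reaction is the preparation of bis(arenesulfonyl) and bis(methanesulfonyl) peroxides from sulfonyl chlorides and alkaline H2O2.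

Step 6 (key step)
Reactants: 6; 11
Product: 12 5,7-bis(benzyloxy)-2-[4-(benzyloxy)phenyl]-4-oxo-4H-chromen-3-yl 2,2,2-trichloroethyl sulfate
Conditions: LDA (1.1 equiv), THF, −78 °C, 30 min; Zn(OPiv)2 (1.2 equiv), −78 → 0 °C; strip THF/iPr2NH in vacuo; CH2Cl2–THF, 11 (1.3 equiv), −78 → −20 °C; aq Na2S2O3
Reagents that add atoms: bis(2,2,2-trichloroethoxysulfonyl) peroxide, ClC(Cl)(Cl)COS(=O)(=O)OOS(=O)(=O)OCC(Cl)(Cl)Cl
Why: Proposed new method: polarity-reversed sulfation (C-nucleophile + O-electrophile): LDA removes the flavone C3–H (the established lithiation site next to C4=O), transmetalation to a halide-free zinc pivalate stops ring-opening of the vinyl-lithium and allows the amine to be evaporated (both halide and iPr2NH would consume the peroxide), and the C3–Zn bond then attacks the weak, low-lying O–O bond of 11 in an ipso SE2 step, expelling TCE-sulfate and forming the C3–O bond with the protected sulfate already attached, with regiochemistry fixed by the metalation site; the closest known reaction types are α-sulfonyloxylation of enol derivatives and arene C–H oxygenation with bis(sulfonyl) peroxides, and oxidation of aryl-metal reagents with peroxides or peresters.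

Step 7
Reactants: 12
Product: 13 kaempferol 3-O-sulfate (5,7-dihydroxy-2-(4-hydroxyphenyl)-4-oxo-4H-chromen-3-yl hydrogen sulfate)
Conditions: 10% Pd/C, HCO2NH4 (10 equiv), H2 (1 atm), THF–MeOH, rt; filter; Dowex 50W-X8 (H+), MeOH–H2O, 0 °C; lyophilise
Reagents that add atoms: none
Why: Pd/C–ammonium formate is the standard reductive cleavage of TCE aryl sulfates and also hydrogenolyses aryl benzyl ethers, the formate buffer protects the acid-labile sulfate from HCl, the tetrasubstituted C2=C3 is not reduced, and cold resin exchange gives the free acid.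

**Compound list**
1 | 2',4',6'-trihydroxyacetophenone | CC(=O)c1c(O)cc(O)cc1O | starting material
2 | benzyl bromide | BrCc1ccccc1 | starting material
3 | 1-[2,4-bis(benzyloxy)-6-hydroxyphenyl]ethan-1-one | CC(=O)c1c(O)cc(OCc2ccccc2)cc1OCc1ccccc1 | intermediate
4 | 4-(benzyloxy)benzaldehyde | O=Cc1ccc(OCc2ccccc2)cc1 | starting material
5 | (E)-1-[2,4-bis(benzyloxy)-6-hydroxyphenyl]-3-[4-(benzyloxy)phenyl]prop-2-en-1-one | O=C(/C=C/c1ccc(OCc2ccccc2)cc1)c1c(O)cc(OCc2ccccc2)cc1OCc1ccccc1 | intermediate
6 | 5,7-bis(benzyloxy)-2-[4-(benzyloxy)phenyl]-4H-chromen-4-one | O=c1cc(-c2ccc(OCc3ccccc3)cc2)oc2cc(OCc3ccccc3)cc(OCc3ccccc3)c12 | intermediate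
7 | 2,2,2-trichloroethanol | OCC(Cl)(Cl)Cl | starting material
8 | sulfuryl chloride | ClS(Cl)(=O)=O | starting material
9 | 2,2,2-trichloroethyl chlorosulfate | ClS(=O)(=O)OCC(Cl)(Cl)Cl | intermediate
10 | hydrogen peroxide | OO | starting material
11 | bis(2,2,2-trichloroethoxysulfonyl) peroxide | ClC(Cl)(Cl)COS(=O)(=O)OOS(=O)(=O)OCC(Cl)(Cl)Cl | intermediate (new reagent)
12 | 5,7-bis(benzyloxy)-2-[4-(benzyloxy)phenyl]-4-oxo-4H-chromen-3-yl 2,2,2-trichloroethyl sulfate | O=c1c(OS(=O)(=O)OCC(Cl)(Cl)Cl)c(-c2ccc(OCc3ccccc3)cc2)oc2cc(OCc3ccccc3)cc(OCc3ccccc3)c12 | intermediate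
13 | kaempferol 3-O-sulfate | O=c1c(OS(=O)(=O)O)c(-c2ccc(O)cc2)oc2cc(O)cc(O)c12 | target

**Totals**
Total steps: 7. Longest linear sequence: 5 (steps 1, 2, 3, 6, 7); the reagent branch is steps 4–5.

**Three steps most likely to fail**
- **Step 6 (proposed new C3–O sulfoxylation).** Risks are protonation back to 6, single-electron transfer (SET) homocoupling, and ring-opening of the metalated flavone. Fallback (known chemistry): hydroxylate C3 of 6 by the known lithiation–borylation–oxidation sequence (LDA; B(OMe)3; H2O2/AcOH) to give 5,7,4'-tri-O-benzylkaempferol. Then sulfate the 3-OH conventionally with 9/Et3N/DMAP to reach the same 12 and continue with step 7.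
- **Step 5 (new peroxide reagent).** Risks are hydrolysis of 9 and instability of 11. Fallback (known chemistry): abandon the peroxide and reverse the polarity. Oxidise 6 to the 3-hydroxyflavone with DMDO (known flavone → flavonol oxidation), sulfate with SO3·NMe3 and isolate as the Bu4N+ salt, then debenzylate with H2/Pd–C.
- **Step 7 (global unmasking and acid liberation).** Risks are chloride slowing debenzylation and desulfation on the acid resin. Fallback: decouple the two deprotections by changing the sulfate protecting group to neopentyl, using the analogous peroxide made from neopentyl chlorosulfate. Remove neopentyl with NaN3/DMF, then run a chloride-free H2/Pd–C debenzylation on the sulfate salt. Keep the product as its Na/K salt if the free acid proves too labile.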